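You want to know whether the excess of right-handed substrate can reach the level asked for, and that can be counted without a rate constant.

| setting | dusk | summer | flask |
|---|---|---|---|
| left-handed substrate | 20 mM | 40 mM | 20 mM |
| right-handed substrate | 20 mM | 40 mM | 20 mM |
| solid reagent | 16 mM | 16 mM | 16.0 mM |
| free catalyst | 0.74 mM | 0.74 mM | 0.74 mM |
| added ligand | 0.60 mM | 0.60 mM | 0.60 mM |
| remark | the very flask that is asked about, followed so far | run made earlier |  |
| time |  |  | 6.0 min |

dusk run (percent of the left-handed substrate and right-handed substrate together charged)

| time / s | right-handed substrate / % | left-handed substrate / % | left-handed product / % |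
|---|---|---|---|
| 10.0 | 50.5 | 50.5 | 0.6 |
| 15.0 | 49.4 | 50.2 | 0.1 |
| 25.0 | 49.5 | 50.4 | 1.1 |
| 40.0 | 48.5 | 48.8 | 1.0 |
| 60.0 | 50.1 | 48.5 | 0.9 |
| 80.0 | 49.1 | 47.2 | 2.5 |

summer run (percent of the left-handed substrate and right-handed substrate together charged)

| time / min | right-handed substrate / % | left-handed substrate / % | left-handed product / % |
|---|---|---|---|
| 0.667 | 50.4 | 49.0 | 1.3 |
| 1.33 | 50.0 | 48.6 | 2.9 |
| 2.00 | 48.0 | 46.8 | 2.9 |
| 3.00 | 48.4 | 45.5 | 3.1 |
| 4.00 | 48.2 | 45.5 | 5.8 |

(scatter of a reading: 0.5 percentage points)

- free catalyst is single-handed; left-handed substrate and right-handed substrate are mirror images of each other, charged as a racemate, each of them at the stated concentration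
- given per volume of solution although it is solid: solid reagent
- at the start none of the solid reagent is in solution

- whether the excess of right-handed substrate over left-handed substrate among what is left of the two reaches 95% by 6.0 min (yes / no)
- the highest excess of right-handed substrate over left-handed substrate among what is left of the two up to 6.0 min

1. Let y be the part of the two substrates together that has reacted, and p the excess of left-handed over right-handed in the product. From a racemic charge, the excess among what is left is then p times y, divided by one minus y.

2. Take the best version of the asked flask, with p equal to one. Reaching 95% then takes y = 48.7%, the needed conversion.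

3. If one reagent serves one substrate, the solid reagent is the limiting reagent on paper: c(solid reagent) = 16.0 mM against 40.0 mM of substrate. That allows y = 40.0%, less than needed, and caps the excess at 66.7%. So my answer is no.

4. Take the poorest version: the asked flask, followed as the dusk run, gains nothing after its last reading at 80.0 s, where the excess reads 1.97%, a figure that carries the scatter of two readings.

5. In the summer run the left-handed substrate read 4.5 percentage points down and the right-handed 1.8 points. So I expect the excess in the asked flask to grow, with p below one, and the top to lie between that scattered reading and that cap.

The forecast says no, with a top of 8% (from 4.5% to 13%), and reaches the same cap by “Even with perfect selectivity”.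

The asked flask gives no, with a top of 3.26%. At 6.00 min, 8.65% has reacted, and the needed conversion is 5.63 times that.

    partner + free catalyst → spent catalyst (k = 0.932 L mol⁻¹ s⁻¹)
    partner + free catalyst + right-handed substrate → free catalyst + right-handed product (k = 103 L² mol⁻² s⁻¹)
    solid reagent ⇌ partner, rate k3*(cs3 - [partner]) while solid is left; crystals form when [partner] > cs3 (solubility = 7.90 mM, k = 0.0362 s⁻¹)
    free catalyst + added ligand ⇌ idle complex (K = 3460 L mol⁻¹, k = 4.90 L mol⁻¹ s⁻¹)
    partner + free catalyst + left-handed substrate → free catalyst + left-handed product (k = 218 L² mol⁻² s⁻¹)

The neighbour flask, like the asked one but with 1.9 mM of free catalyst, has reacted 21.0% at the same time, still below the needed conversion, and its top is 8.54%.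

The numbers in the tables are simulated on assumed constants; the scatter is artificial.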